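## Analysis of the target

Guanipiperazine A is a 14-membered meta,para-cyclophane built on a piperazine: piperazine C2 and C5 each carry one benzylic CH2, the first bonded to C1 of ring A (a 1,3,4,5-tetrasubstituted benzene) and the second to C1 of ring B (a para-phenylene), and an ether oxygen joins ring A C3 to ring B C4. Ring A also bears a free hydroxyl at C4 and, at C5, a bond to C8 of a guanine, so the phenol sits between the ether oxygen and the purine. The only stereocentres are piperazine C2 and C5; both are S, which places the two benzylic arms cis, as in a cyclodipeptide of two L-arylalanines. The groups that need care are the two secondary amines, the electron-rich phenol and the purine, which is poorly soluble, has several acidic N–H bonds and binds metals. The difficulties are the strain of the cyclophane, the cis placement of two different aryl arms on an otherwise symmetric core, and the late C–C bond between purine C8 and the hindered ring A C5; together they call for four separately addressable aromatic sites (ring B C4, ring A C3–O, C4–O and C5). The plan rests on one feature: each stereocentre is a CH flanked by a nitrogen and one ArCH2 group, that is, the α-carbon of an arylalanine at the amine oxidation level. The bonds piperazine C2–CH2 (to ring A) and C5–CH2 (to ring B) are therefore Cα–Cβ bonds that two aldol condensations of a glycine anhydride with two benzaldehydes can make, and both stereocentres then come from hydrogenation of the two C=C bonds.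

## Retrosynthetic reasoning

**18 ⇒ 17 ⇒ 15 + 16.** The bond between purine C8 and ring A C5 is cut first. It is the only bond joining the heterocycle to the cyclophane, and cutting it lets the purine arrive ready-made and confines its solubility problems to the last two steps. The forward reaction is a Suzuki–Miyaura coupling of the ring A boronate 15 with the C8 bromide of nucleoside 16. The sugar of 16 blocks N9 and keeps the purine soluble; an acidic hydrolysis then removes it from 17 together with the two carbamates.

**15 ⇒ 14 ⇒ 13.** The C5–B bond is traced back through a C5–I bond to a C5–H bond. This works because in 13 the C4 hydroxyl is free and C5 is the only open position ortho or para to it, so an electrophile has one place to go. The consequence for the whole plan is that the C4 oxygen must be unmasked under mild conditions before the purine arrives. Ring A is therefore carried with a hydrogenolysable benzyl ether at C4, not a methyl ether.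

**13 ⇒ 12.** This is a protecting-group exchange, not a skeletal cut. One hydrogenolysis removes the O-benzyl and both N-benzyl groups of 12, and the amines are capped as carbamates in the same flask. It is placed after the macrocyclisation because only then is the aryl bromide gone.

**12 ⇒ 11.** The ether bond between the ring A C3 oxygen and ring B C4 is cut. The oxygen is native to the catechol-type ring A, and ring B can carry a bromide from the start, so the forward step is an intramolecular Ullmann etherification. It is run on the flexible piperazine, not on the flat bis-lactam, and on tertiary amines that cannot compete as nucleophiles.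

**11 ⇒ 9.** Both lactam carbonyls are returned, and the C3 phenol is masked as an acetal. Forward, a hydride reduction with a boron hydride converts the two amides into amines, and the acidic alcoholysis that breaks the amine–boron adducts also frees the phenol (via 10).

**9 ⇒ 8 ⇒ 7.** Four hydrogens are removed to give the bis-arylidene 8. Forward, one catalyst-controlled asymmetric hydrogenation reduces both C=C bonds and sets both stereocentres, with the cis relationship built in. The N-benzyl groups of 8 are put on 7 beforehand, because the N–H compound is too insoluble for a homogeneous catalyst and N,N'-dialkyl bis-arylidene diketopiperazines are the substrate type for which this hydrogenation is established.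

**7 ⇒ 2 + 4 + 5.** Both exocyclic C=C bonds are cut. This is the central disconnection: all carbon atoms of the cyclophane come from three simple pieces, and the two aldehydes already carry the handles for the ether bridge (ring A oxygens in 4, ring B bromide in 5). The forward reaction has to deliver one of each aldehyde and Z geometry at both alkenes.

**2 ⇒ 1 and 4 ⇒ 3.** N,N'-Diacetylation of 1 gives the doubly activated glycine anhydride 2. Acetal protection of the free hydroxyl of 3 gives aldehyde 4, with its two oxygens differentiated for later use.

## Alternatives that were turned down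

Alternative 1: The C8–N7 and C8–N9 bonds of the imidazole ring are cut, so the purine is annulated last. Forward, the macrocyclic salicylaldehyde A2 condenses with 2,5,6-triaminopyrimidin-4(3H)-one A3, and oxidation of the adduct closes the imidazole ring and gives the di-Boc-protected natural product A1. Acidolysis of A1 would then release the target.
- For: no cross-coupling of a purine is needed, A3 is a commodity, and the one-carbon handle of A2 can be placed by phenol-directed ortho-formylation. On end-game step count the path through A1 is as good as or better than the iodination, borylation and coupling sequence chosen here.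
- Against: the key step builds none of the cyclophane. A2 still needs the whole macrocycle with both stereocentres, so a skeleton-building plan such as the chosen one is required anyway. The oxidative ring closure to A1 must also be run next to an electron-rich free phenol, and A3 is polar and air-sensitive.
- Comparison: the chosen strategy puts its key step where the carbon skeleton is made, and keeps the annulation leading to A1 as the fallback for the purine attachment.

Alternative 2: Two C–C bonds of ring B are cut, so ring B is built during macrocyclisation. Forward, the tethered pyrone–ynol ether A5 undergoes an intramolecular Diels–Alder reaction between pyrone C3/C6 and the aryl ethynyl ether on heating, and the bridged bicyclic lactone adduct aromatises by decarboxylation to O-methylpiperazinomycin bis(methyl carbamate) A4.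
- For: ring and macrocycle close together, the strain is taken up before aromatisation, and the ynol ether oxygen becomes the diaryl ether oxygen. On the risk of the macrocyclisation itself this may be stronger than an Ullmann closure.
- Against: A5 needs a chiral cis-piperazine carrying a pyranone side chain and a thermally fragile ethynyl ether, each made by a multi-step sequence, and the stereocentres must be set separately. A4 also carries methyl carbamates and a methyl ether that need harsh cleavage before the purine can be attached.
- Comparison: the chosen strategy reaches the complete carbon skeleton 7 in three steps from commodity aldehydes and sets both stereocentres in one catalytic step. The price is a conventional Ullmann ring closure.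

Alternative 3: The N–C and C–C bonds at the ring B-side stereocentre are cut, so the piperazine is closed last by the tin amine protocol. Forward, the stannylmethyl diamine A7 condenses with 2-(4-bromophenyl)acetaldehyde A8, and oxidation of the C–Sn bond by Cu(OTf)2 with 2,6-lutidine triggers radical 6-endo cyclisation onto the imine to give the mono-Boc cis-piperazine A6.
- For: the piperazine is formed directly at the amine oxidation level, with no amide reduction, and the two nitrogens of A6 come out differentiated. On these two points it is stronger than the chosen route.
- Against: A7 is not a commodity, and its stereocentre needs its own asymmetric synthesis. A8 is an enolisable arylacetaldehyde prone to self-condensation and imine–enamine tautomerism. The second stereocentre of A6 depends on substrate control in a radical cyclisation, and cis selectivity for a 2,5-pattern is not assured. Stoichiometric Cu(OTf)2 and an organotin reagent are required, and the nitrogen differentiation is not needed for a target with two N–H groups.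
- Comparison: the chosen strategy sets both centres together under catalyst control with the cis relationship enforced, and needs no chiral-pool building block.

Key step: step 3

Remark on the chemistry: 8-bromo-2'-deoxyguanosine (16) serves as the commercially available, soluble, N9-blocked form of 8-bromoguanine; the ligand enantiomer in step 5 is the one that leads to the (S,S) series, fixed beforehand by a calibration run.

## Route

Step 1
Reactants: 1 glycine anhydride (piperazine-2,5-dione)
Product: 2 1,4-diacetylpiperazine-2,5-dione
Conditions: Ac2O (neat), reflux; evaporate; recrystallise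
Reagents that add atoms: acetic anhydride, CC(=O)OC(C)=O
Why: Exhaustive N-acetylation of the bis-lactam in boiling anhydride; the two imide nitrogens acidify both ring CH2 groups and later act as internal acetyl donors.

Step 2
Reactants: 3 4-(benzyloxy)-3-hydroxybenzaldehyde
Product: 4 4-(benzyloxy)-3-(methoxymethoxy)benzaldehyde
Conditions: MOMCl, K2CO3, acetone, 0 °C to rt
Reagents that add atoms: chloromethyl methyl ether (MOMCl), COCCl
Why: Williamson-type O-alkylation of the phenoxide to the MOM acetal. The acetal withstands carbonate, hydride base, hydrogenation and borane and is later cleaved by the methanolic acid of step 6, while the C4 benzyl ether stays until step 8.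

Step 3
Reactants: 2 1,4-diacetylpiperazine-2,5-dione; 4 4-(benzyloxy)-3-(methoxymethoxy)benzaldehyde; 5 4-bromobenzaldehyde
Product: 7 (3Z,6Z)-3-[4-(benzyloxy)-3-(methoxymethoxy)benzylidene]-6-(4-bromobenzylidene)piperazine-2,5-dione, via mono-arylidene N-acetyl diketopiperazine 6 (not isolated)
Conditions: 2 (1.1 equiv), 4 (1.0 equiv), Cs2CO3 (1.1 equiv), DMF, N2, rt; then 5 (1.3 equiv), Cs2CO3 (1.5 equiv), 85 °C; pour into water, filter, triturate (final purification after step 4)
Reagents that add atoms: none
Why: Cs2CO3 deprotonates a ring CH2 of 2 (acidified by the flanking imide carbonyl), the enolate adds to aldehyde 4, the aldolate oxygen takes the acetyl group from the neighbouring ring nitrogen through a five-membered tetrahedral intermediate (N-to-O acyl shift), and E1cB loss of acetate gives the Z-mono-arylidene 6. In 6 the new enamide N–H is the most acidic site, so at room temperature 6 rests as its N-anion and a second condensation with 4 is held back; on warming with more base the CH2 next to the surviving N-acetyl group enolises and repeats the same addition, acyl shift and elimination on 5 to give 7. The closest known reaction type is the stepwise base-mediated aldol condensation of 1,4-diacetylpiperazine-2,5-dione with two different aryl aldehydes, here run in one flask. No ring is closed and no stereocentre is formed; the two new C=C bonds are the bonds that become piperazine C2–CH2 (ring A) and C5–CH2 (ring B). The selectivity needed is one of each aldehyde, secured by sequential addition, by the drop in CH acidity once the first acetyl group is spent, and by giving the less electrophilic aldehyde 4 the more reactive methylene and the more electrophilic 5 the sluggish second one. The Z,Z geometry is the thermodynamic outcome, since in an E isomer the aryl ring would clash with the lactam carbonyl. Aryl bromide, benzyl ether and MOM acetal are inert to carbonate in DMF.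

Step 4
Reactants: 7 (3Z,6Z)-3-[4-(benzyloxy)-3-(methoxymethoxy)benzylidene]-6-(4-bromobenzylidene)piperazine-2,5-dione
Product: 8 (3Z,6Z)-1,4-dibenzyl-3-[4-(benzyloxy)-3-(methoxymethoxy)benzylidene]-6-(4-bromobenzylidene)piperazine-2,5-dione
Conditions: NaH, DMF, 0 °C; BnBr, 0 °C to rt, light excluded
Reagents that add atoms: benzyl bromide, BrCc1ccccc1
Why: Double N-alkylation of the lactam anions makes the insoluble bis-arylidene soluble and gives the N,N'-dialkyl substrate type for which iridium-catalysed double hydrogenation of bis-arylidene diketopiperazines is established. The benzyl groups later leave in the same hydrogenolysis as the O-benzyl group; light is excluded to keep the Z,Z geometry.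

Step 5
Reactants: 8 (3Z,6Z)-1,4-dibenzyl-3-[4-(benzyloxy)-3-(methoxymethoxy)benzylidene]-6-(4-bromobenzylidene)piperazine-2,5-dione
Product: 9 (3S,6S)-1,4-dibenzyl-3-[4-(benzyloxy)-3-(methoxymethoxy)benzyl]-6-(4-bromobenzyl)piperazine-2,5-dione (cis)
Conditions: [Ir(cod)Cl]2 (1 mol %), SpinPHOX-type spiro phosphine–oxazoline (2.2 mol %), NaB[3,5-(CF3)2C6H3]4 (2.5 mol %), H2 (30 bar), CH2Cl2, 25 °C
Reagents that add atoms: none
Why: Double asymmetric hydrogenation of the two trisubstituted enamide C=C bonds by the cationic catalyst formed from [Ir(cod)Cl]2, the phosphine–oxazoline and NaB[3,5-(CF3)2C6H3]4 (monovalent iridium precatalyst, trivalent iridium dihydride in the cycle). The ligand fixes the face of H2 addition at C3 (S), and the second addition is expected on the same face, under catalyst control reinforced by the new benzyl group shielding the other face, so C6 is also S and the ring is cis. The homogeneous catalyst should leave aryl bromide, benzyl ether, N-benzyl and MOM groups alone.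

Step 6
Reactants: 9 (3S,6S)-1,4-dibenzyl-3-[4-(benzyloxy)-3-(methoxymethoxy)benzyl]-6-(4-bromobenzyl)piperazine-2,5-dione
Product: 11 2-(benzyloxy)-5-{[(2S,5S)-1,4-dibenzyl-5-(4-bromobenzyl)piperazin-2-yl]methyl}phenol, via MOM-protected dibenzylpiperazine 10 (not isolated)
Conditions: BH3·SMe2, THF, 65 °C; then MeOH, HCl (3 M in MeOH), 60 °C; aq. NaHCO3 work-up
Reagents that add atoms: none
Why: Borane reduction of both tertiary lactams gives the piperazine 10, held in the flask as its amine–borane complex; no base is present, so the α-stereocentres cannot epimerise, and once the carbonyls are gone they are configurationally fixed. Hot methanolic HCl then cleaves the amine–borane bonds and the MOM acetal in one operation and exposes the ring A C3 phenol; aryl bromide and benzyl ether are inert to both reagents.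

Step 7
Reactants: 11 2-(benzyloxy)-5-{[(2S,5S)-1,4-dibenzyl-5-(4-bromobenzyl)piperazin-2-yl]methyl}phenol
Product: 12 N,N'-dibenzyl-O-benzylpiperazinomycin: the 14-membered macrocycle in which the (2S,5S)-1,4-dibenzylpiperazine carries at C2 the CH2 to ring A C1 and at C5 the CH2 to ring B C1, with an ether oxygen from ring A C3 to ring B C4 and a benzyloxy group at ring A C4
Conditions: CuI (0.5 equiv), N,N-dimethylglycine (1.5 equiv), Cs2CO3 (3 equiv), 1,4-dioxane, 100 °C, slow addition to 2 mM, Ar
Reagents that add atoms: none
Why: Intramolecular Ullmann diaryl ether synthesis: the phenoxide on ring A C3, formed with Cs2CO3, is arylated by the ring B bromide at the CuI–N,N-dimethylglycine complex (monovalent copper), with high dilution favouring closure of the 14-membered ring over oligomers. The nitrogens are tertiary and cannot compete as nucleophiles.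

Step 8
Reactants: 12 N,N'-dibenzyl-O-benzylpiperazinomycin
Product: 13 N,N'-di-Boc-piperazinomycin (the macrocycle of 12 with free OH at ring A C4 and a tert-butoxycarbonyl group on each piperazine nitrogen; S,S)
Conditions: H2 (3 bar), Pd(OH)2/C, Boc2O (2.5 equiv), EtOH/EtOAc, 40 °C; then K2CO3, MeOH, rt (cleaves any O-Boc)
Reagents that add atoms: di-tert-butyl dicarbonate (Boc2O), CC(C)(C)OC(=O)OC(=O)OC(C)(C)C
Why: Hydrogenolysis over Pd(OH)2/C cleaves the O-benzyl ether and both N-benzyl groups, which is possible now that the aryl bromide is gone. The secondary amines are trapped as tert-butyl carbamates as they form, which also keeps them from poisoning the catalyst; the diaryl ether and the stereocentres are untouched.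

Step 9
Reactants: 13 N,N'-di-Boc-piperazinomycin
Product: 14 5-iodo-N,N'-di-Boc-piperazinomycin (iodine at ring A C5, ortho to the hydroxyl)
Conditions: NIS (1.05 equiv), TsOH·H2O (10 mol %), CH2Cl2/MeCN, 0 °C to rt, dark
Reagents that add atoms: N-iodosuccinimide, O=C1CCC(=O)N1I
Why: Electrophilic aromatic iodination directed by the free phenol: on ring A the only open position ortho or para to the hydroxyl is C5, and the phenol ring is far more reactive than the alkyl aryl ether ring B, so one equivalent of NIS should iodinate C5 only.

Step 10
Reactants: 14 5-iodo-N,N'-di-Boc-piperazinomycin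
Product: 15 5-(4,4,5,5-tetramethyl-1,3,2-dioxaborolan-2-yl)-N,N'-di-Boc-piperazinomycin (pinacol boronate at ring A C5)
Conditions: B2pin2, Pd(dppf)Cl2 (5 mol %), KOAc, 1,4-dioxane, 85 °C
Reagents that add atoms: bis(pinacolato)diboron, CC1(C)OB(OC1(C)C)B1OC(C)(C)C(C)(C)O1
Why: Miyaura borylation: zerovalent palladium inserts into the C–I bond, acetate-assisted transmetalation with the diboron follows, and reductive elimination gives the boronate. Free phenols and carbamates are tolerated with KOAc as base.

Step 11
Reactants: 15 5-(pinacolboryl)-N,N'-di-Boc-piperazinomycin; 16 8-bromo-2'-deoxyguanosine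
Product: 17 8-aryl-2'-deoxyguanosine in which guanine C8 is bonded to ring A C5 of N,N'-di-Boc-piperazinomycin
Conditions: Pd(OAc)2 (5 mol %), SPhos (10 mol %), K3PO4, 1,4-dioxane/H2O 3:1, 80 °C
Reagents that add atoms: none
Why: Suzuki–Miyaura coupling of an arylboron reagent with the C8 bromide of the unprotected nucleoside in aqueous base, a known coupling type that also tolerates ortho-hydroxyaryl boron partners. The deoxyribose blocks N9 and keeps the purine in solution, and the electron-rich biaryl phosphine is chosen so that transmetalation outruns protodeboronation.

Step 12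
Reactants: 17 8-aryl-2'-deoxyguanosine of N,N'-di-Boc-piperazinomycin
Product: 18 guanipiperazine A
Conditions: TFA/H2O 9:1, 0 °C to 40 °C; evaporate; aq. NH3 to pH 8, reversed-phase purification
Reagents that add atoms: none
Why: Acidolysis removes both Boc groups (tert-butyl cation lost as isobutene, then decarboxylation). The aqueous acid also hydrolyses the N-glycosidic bond through an oxocarbenium ion (depurination), which is especially easy for 2'-deoxynucleosides with a C8 aryl group; the piperazine stereocentres have no acidifying neighbour and are not touched.

## Compound list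

1 | glycine anhydride (piperazine-2,5-dione) | O=C1CNC(=O)CN1 | starting material
2 | 1,4-diacetylpiperazine-2,5-dione | CC(=O)N1CC(=O)N(C(C)=O)CC1=O | intermediate
3 | 4-(benzyloxy)-3-hydroxybenzaldehyde | O=Cc1ccc(OCc2ccccc2)c(O)c1 | starting material
4 | 4-(benzyloxy)-3-(methoxymethoxy)benzaldehyde | O=Cc1ccc(OCc2ccccc2)c(OCOC)c1 | intermediate
5 | 4-bromobenzaldehyde | O=Cc1ccc(Br)cc1 | starting material
6 | (Z)-1-acetyl-3-[4-(benzyloxy)-3-(methoxymethoxy)benzylidene]piperazine-2,5-dione (formed in the flask, not isolated) | CC(=O)N1CC(=O)N/C(=C\c2ccc(OCc3ccccc3)c(OCOC)c2)C1=O | intermediate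
7 | (3Z,6Z)-3-[4-(benzyloxy)-3-(methoxymethoxy)benzylidene]-6-(4-bromobenzylidene)piperazine-2,5-dione | O=C1N/C(=C\c2ccc(Br)cc2)C(=O)N/C1=C\c1ccc(OCc2ccccc2)c(OCOC)c1 | intermediate
8 | (3Z,6Z)-1,4-dibenzyl-3-[4-(benzyloxy)-3-(methoxymethoxy)benzylidene]-6-(4-bromobenzylidene)piperazine-2,5-dione | O=C1N(Cc2ccccc2)/C(=C\c2ccc(Br)cc2)C(=O)N(Cc2ccccc2)/C1=C\c1ccc(OCc2ccccc2)c(OCOC)c1 | intermediate
9 | (3S,6S)-1,4-dibenzyl-3-[4-(benzyloxy)-3-(methoxymethoxy)benzyl]-6-(4-bromobenzyl)piperazine-2,5-dione | O=C1N(Cc2ccccc2)[C@@H](Cc2ccc(Br)cc2)C(=O)N(Cc2ccccc2)[C@H]1Cc1ccc(OCc2ccccc2)c(OCOC)c1 | intermediate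
10 | (2S,5S)-1,4-dibenzyl-2-[4-(benzyloxy)-3-(methoxymethoxy)benzyl]-5-(4-bromobenzyl)piperazine (held in the flask as its amine–borane complex, not isolated) | C1N(Cc2ccccc2)[C@@H](Cc2ccc(Br)cc2)CN(Cc2ccccc2)[C@H]1Cc1ccc(OCc2ccccc2)c(OCOC)c1 | intermediate
11 | 2-(benzyloxy)-5-{[(2S,5S)-1,4-dibenzyl-5-(4-bromobenzyl)piperazin-2-yl]methyl}phenol | C1N(Cc2ccccc2)[C@@H](Cc2ccc(Br)cc2)CN(Cc2ccccc2)[C@H]1Cc1ccc(OCc2ccccc2)c(O)c1 | intermediate
12 | N,N'-dibenzyl-O-benzylpiperazinomycin (S,S) | C(Oc1ccc2cc1Oc1ccc(cc1)C[C@H]3CN(Cc4ccccc4)[C@H](CN3Cc3ccccc3)C2)c1ccccc1 | intermediate
13 | N,N'-di-Boc-piperazinomycin (S,S) | Oc1ccc2cc1Oc1ccc(cc1)C[C@H]3CN(C(=O)OC(C)(C)C)[C@H](CN3C(=O)OC(C)(C)C)C2 | intermediate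
14 | 5-iodo-N,N'-di-Boc-piperazinomycin | Oc1c(I)cc2cc1Oc1ccc(cc1)C[C@H]3CN(C(=O)OC(C)(C)C)[C@H](CN3C(=O)OC(C)(C)C)C2 | intermediate
15 | 5-(4,4,5,5-tetramethyl-1,3,2-dioxaborolan-2-yl)-N,N'-di-Boc-piperazinomycin | Oc1c(B4OC(C)(C)C(C)(C)O4)cc2cc1Oc1ccc(cc1)C[C@H]3CN(C(=O)OC(C)(C)C)[C@H](CN3C(=O)OC(C)(C)C)C2 | intermediate
16 | 8-bromo-2'-deoxyguanosine | C1[C@@H]([C@H](O[C@H]1n3c(Br)nc4c3nc(N)[nH]c4=O)CO)O | starting material
17 | 8-aryl-2'-deoxyguanosine of N,N'-di-Boc-piperazinomycin (guanine C8 bonded to ring A C5) | C1[C@@H]([C@H](O[C@H]1n3c(-c5cc6cc(c5O)Oc5ccc(cc5)C[C@H]5CN(C(=O)OC(C)(C)C)[C@H](CN5C(=O)OC(C)(C)C)C6)nc4c3nc(N)[nH]c4=O)CO)O | intermediate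
18 | guanipiperazine A | Nc1nc2nc(-c3cc4cc(c3O)Oc3ccc(cc3)C[C@H]3CN[C@H](CN3)C4)[nH]c2c(=O)[nH]1 | target

## Step count and risk

Total step count: 12. Longest linear sequence: 11 steps (step 1 or step 2, then steps 3 to 12).

Least certain steps:

**Step 3 (key step).**
- Risk: the one-of-each stoichiometry can scramble, either by a second condensation of 4 before 5 is added or by condensation of left-over 2 with 5. Hydrolytic loss of the last N-acetyl group from 6 before the second condensation would stop the sequence at the mono-arylidene. The low solubility of the products makes any such mixture hard to purify.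
- Fallback: it sets out from 2 and 5 and comes back to the route at 7. The two condensations are run as separate operations in the reverse order. An excess of 2 is condensed with 5 (Et3N, DMF, rt) to give (Z)-1-acetyl-3-(4-bromobenzylidene)piperazine-2,5-dione F1, which is crystallised free of symmetric product. F1 is then condensed with 4 (Cs2CO3, DMF, 85 °C) to give 7.

**Step 5.**
- Risk: facial selectivity may erode, or the reduction may stall after the first C=C bond, because the N-benzyl groups are larger than the N-methyl groups for which this catalyst type is proven. Z/E isomerisation of 8 in light would lower the enantiomeric purity further, and slow reductive loss of bromine is possible.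
- Fallback: it sets out from 8 and comes back to the route at 9. Compound 8 is hydrogenated with the achiral catalyst [Ir(cod)(PCy3)(py)]PF6 (H2, CH2Cl2). The second addition should occur anti to the first benzyl group and give the racemic cis-diketopiperazine F2, whose enantiomers are separated by preparative chromatography on a chiral stationary phase to give 9.

**Step 7.**
- Risk: intermolecular O-arylation to oligomers may outrun closure of the strained meta,para-cyclophane, and the bromide may be lost reductively at 100 °C.
- Fallback: it sets out from 11 and comes back to the route at 12. The bromide of 11 is converted into the arylboronic acid F3 (B2(OH)4, Pd(OAc)2, XPhos, KOAc, EtOH, 80 °C). F3 is cyclised at room temperature by oxidative Chan–Lam etherification (Cu(OAc)2, Et3N, 4 Å molecular sieves, CH2Cl2, air, high dilution) to give 12.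

**Step 11.**
- Risk: protodeboronation of the ortho-hydroxyaryl boronate in aqueous base may be faster than transmetalation, the unprotected guanine nucleoside may sequester palladium, and the lipophilic boronate and polar nucleoside may not share a solvent well.
- Fallback: it sets out from 13 and comes back to the route at 18, so that it also bypasses steps 9 and 10. The imidazole ring of the purine is built on the arene. Phenol 13 is ortho-formylated (MgCl2, Et3N, paraformaldehyde, MeCN, reflux; C5 is the only open ortho position) to the macrocyclic salicylaldehyde F4. F4 is condensed with 2,5,6-triaminopyrimidin-4(3H)-one A3 and cyclised oxidatively (Na2S2O5, DMF, 110 °C, open to air) to N,N'-di-Boc guanipiperazine A F5. Treatment of F5 with TFA/H2O gives 18.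

## Further compounds

F1 | step 3 | (Z)-1-acetyl-3-(4-bromobenzylidene)piperazine-2,5-dione | CC(=O)N1CC(=O)N/C(=C\c2ccc(Br)cc2)C1=O
F2 | step 5 | racemic cis-1,4-dibenzyl-3-[4-(benzyloxy)-3-(methoxymethoxy)benzyl]-6-(4-bromobenzyl)piperazine-2,5-dione (9 together with its (3R,6R) enantiomer) | O=C1N(Cc2ccccc2)[C@@H](Cc2ccc(Br)cc2)C(=O)N(Cc2ccccc2)[C@H]1Cc1ccc(OCc2ccccc2)c(OCOC)c1.O=C1N(Cc2ccccc2)[C@H](Cc2ccc(Br)cc2)C(=O)N(Cc2ccccc2)[C@@H]1Cc1ccc(OCc2ccccc2)c(OCOC)c1
F3 | step 7 | [4-({(2S,5S)-1,4-dibenzyl-5-[4-(benzyloxy)-3-hydroxybenzyl]piperazin-2-yl}methyl)phenyl]boronic acid | C1N(Cc2ccccc2)[C@@H](Cc2ccc(B(O)O)cc2)CN(Cc2ccccc2)[C@H]1Cc1ccc(OCc2ccccc2)c(O)c1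
F4 | step 11 | 5-formyl-N,N'-di-Boc-piperazinomycin (macrocyclic salicylaldehyde, CHO at ring A C5) | O=Cc1cc2cc(c1O)Oc1ccc(cc1)C[C@H]1CN(C(=O)OC(C)(C)C)[C@H](CN1C(=O)OC(C)(C)C)C2
F5 | step 11 | N,N'-di-Boc guanipiperazine A | Nc1nc2nc(-c3cc4cc(c3O)Oc3ccc(cc3)C[C@H]3CN(C(=O)OC(C)(C)C)[C@H](CN3C(=O)OC(C)(C)C)C4)[nH]c2c(=O)[nH]1
A1 | alternative 1 | N,N'-di-Boc guanipiperazine A | Nc1nc2nc(-c3cc4cc(c3O)Oc3ccc(cc3)C[C@H]3CN(C(=O)OC(C)(C)C)[C@H](CN3C(=O)OC(C)(C)C)C4)[nH]c2c(=O)[nH]1
A2 | alternative 1 | 5-formyl-N,N'-di-Boc-piperazinomycin (macrocyclic salicylaldehyde) | O=Cc1cc2cc(c1O)Oc1ccc(cc1)C[C@H]1CN(C(=O)OC(C)(C)C)[C@H](CN1C(=O)OC(C)(C)C)C2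
A3 | alternative 1 | 2,5,6-triaminopyrimidin-4(3H)-one | Nc1nc(N)c(N)c(=O)[nH]1
A4 | alternative 2 | O-methylpiperazinomycin bis(methyl carbamate) | COc1ccc2cc1Oc1ccc(cc1)C[C@H]3CN(C(=O)OC)[C@H](CN3C(=O)OC)C2
A5 | alternative 2 | dimethyl (2S,5S)-2-[3-(ethynyloxy)-4-methoxybenzyl]-5-[(2-oxo-2H-pyran-5-yl)methyl]piperazine-1,4-dicarboxylate | C1N(C(=O)OC)[C@@H](Cc2ccc(=O)oc2)CN(C(=O)OC)[C@H]1Cc1ccc(OC)c(OC#C)c1
A6 | alternative 3 | tert-butyl (2S,5S)-2-[3-(benzyloxy)-4-methoxybenzyl]-5-(4-bromobenzyl)piperazine-1-carboxylate (cis) | Brc1ccc(C[C@H]2CN(C(=O)OC(C)(C)C)[C@H](CN2)Cc3ccc(OC)c(OCc4ccccc4)c3)cc1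
A7 | alternative 3 | tert-butyl {(2S)-1-amino-3-[3-(benzyloxy)-4-methoxyphenyl]propan-2-yl}[(tributylstannyl)methyl]carbamate | NC[C@H](Cc1ccc(OC)c(OCc2ccccc2)c1)N(C(=O)OC(C)(C)C)C[Sn](CCCC)(CCCC)CCCC
A8 | alternative 3 | 2-(4-bromophenyl)acetaldehyde | O=CCc1ccc(Br)cc1
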